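**Retrosynthetic overview**

1. The target is a mirror-symmetric pentamer: two 2-butanoyl-4,4-dimethylcyclohexane-1,3,5-trione rings (A, E) hang by CH2 bridges on a tris(butanoylphloroglucinol) core (B–C–D). The last three steps only unmask: two isoxazoles (N–O hydrogenolysis, then hydrolysis) and nine benzyl ethers (H2).
2. Rings A and E are closed last and together by a two-directional double Dieckmann (intramolecular Claisen) condensation of 14. In each end ring the enolate of C2 (the carbon carrying the ArCH2 bridge) attacks the ester carbon C1, which sits on isoxazole C4 (= ring carbon C6, the later butanoyl-bearing carbon).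
3. Enabling feature: in rings A and E the quaternary C4 (CMe2) leaves C2 as the only enolisable carbon next to the C3 ketone, and C1 is a carboxyl-level carbon on C6. The C5/C6/butanoyl-carbon 1,3-dicarbonyl can be locked as an isoxazole (O on C5, N on the butanoyl carbon), so the ester has no acidic neighbour. The mirror plane through ring C lets both masked poly-β-carbonyl chains fold in one operation.
4. Bis-chain precursor 14 comes from ring C (ketone 3) and two benzylic alcohols 13 by double Friedel–Crafts benzylation. 13 comes from 3 and vinyl ketone 10 (Friedel–Crafts conjugate addition), then formylation and reduction. 10 comes from isoxazole 7 by lateral carbanion acylation.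
5. Order of ring formation: isoxazoles (step 2); aromatic rings B, C, D taken ready-made from 1,3,5-tris(benzyloxy)benzene; rings A and E together (step 8).

Key step: step 8

Assumption: the target has no stereocentre and no intermediate of the route has one. Each β-tricarbonyl, enol and enaminone unit is drawn as one tautomer. 1,3,5-Tris(benzyloxy)benzene is taken as a purchasable compound.

**Route**

Step 1
Reactants: 1 1,3,5-tris(benzyloxy)benzene; 2 butanoic acid
Product: 3 1-[2,4,6-tris(benzyloxy)phenyl]butan-1-one
Conditions: 2 premixed with (CF3CO)2O, CH2Cl2, 0 °C; then 1, 0 °C to rt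
Reagents that add atoms: none
Why: Friedel–Crafts acylation through the mixed butanoic trifluoroacetic anhydride should acylate the strongly activated tribenzyl ether once, because the first acyl group deactivates the ring.

Step 2
Reactants: 4 butanal oxime; 5 methyl 4-methyl-3-oxopentanoate
Product: 7 methyl 5-(propan-2-yl)-3-propyl-1,2-oxazole-4-carboxylate, via N-hydroxybutanimidoyl chloride 6 (not isolated)
Conditions: N-chlorosuccinimide, DMF, rt; then 5, NaOMe, MeOH, 0 °C to rt
Reagents that add atoms: none
Why: Chlorination of the aldoxime gives the hydroximoyl chloride, which the sodium enolate of the β-keto ester should attack at carbon, followed by closure of the oxime oxygen onto the ketone and loss of water (isoxazole synthesis from a hydroximoyl chloride and a β-keto ester), placing propyl at C3, the ester at C4 and isopropyl at C5.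

Step 3
Reactants: 7 methyl 5-(propan-2-yl)-3-propyl-1,2-oxazole-4-carboxylate; 8 3-chloropropanoyl chloride
Product: 10 methyl 5-(2-methyl-3-oxopent-4-en-2-yl)-3-propyl-1,2-oxazole-4-carboxylate, via β-chloro ketone 9 (not isolated)
Conditions: LiN(iPr)2, THF, −78 °C; cannulated into 8 (2 equiv), THF, −78 °C; then Et3N, −78 °C to rt
Reagents that add atoms: none
Why: Lateral deprotonation at the methine of the 5-isopropyl group (a vinylogous ester enolate stabilised through the isoxazole C5=C4 bond and the 4-ester), C-acylation by the acid chloride and E1cB loss of HCl should give the vinyl ketone with the quaternary carbon in place (lateral metalation–acylation, then β-elimination).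

Step 4
Reactants: 3 1-[2,4,6-tris(benzyloxy)phenyl]butan-1-one; 10 methyl 5-(2-methyl-3-oxopent-4-en-2-yl)-3-propyl-1,2-oxazole-4-carboxylate
Product: 11 methyl 5-{5-[2,4,6-tris(benzyloxy)-3-butanoylphenyl]-2-methyl-3-oxopentan-2-yl}-3-propyl-1,2-oxazole-4-carboxylate
Conditions: Sc(OTf)3 (10 mol %), MeCN, rt to 40 °C; equimolar partners, the vinyl ketone added slowly to the arene
Reagents that add atoms: none
Why: Lewis-acid-catalysed Friedel–Crafts conjugate addition of the trialkoxyarene C–H across the unhindered terminal carbon of the activated vinyl ketone should give the aryl-CH2-CH2-ketone as a pure addition in which every atom of both partners ends in 11, and a second alkylation should be slower because in 11 the last free ring carbon lies between two benzyloxy groups that are both turned towards it while the benzyloxy group between the butanoyl group and the new chain is twisted out of conjugation.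

Step 5
Reactants: 11 methyl 5-{5-[2,4,6-tris(benzyloxy)-3-butanoylphenyl]-2-methyl-3-oxopentan-2-yl}-3-propyl-1,2-oxazole-4-carboxylate
Product: 12 methyl 5-{5-[2,4,6-tris(benzyloxy)-3-butanoyl-5-formylphenyl]-2-methyl-3-oxopentan-2-yl}-3-propyl-1,2-oxazole-4-carboxylate
Conditions: Cl2CHOMe, AgOTf, CH2Cl2, −78 °C; aq NaHCO3
Reagents that add atoms: dichloromethyl methyl ether, COC(Cl)Cl; water, O
Why: Rieche formylation, in which the chloro(methoxy)carbenium ion released by AgOTf should attack the only remaining aromatic C–H of the trialkoxy ring at a temperature where ketones, ester and benzyl ethers are inert, and hydrolysis on work-up releases the aldehyde.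

Step 6
Reactants: 12 methyl 5-{5-[2,4,6-tris(benzyloxy)-3-butanoyl-5-formylphenyl]-2-methyl-3-oxopentan-2-yl}-3-propyl-1,2-oxazole-4-carboxylate
Product: 13 methyl 5-{5-[2,4,6-tris(benzyloxy)-3-butanoyl-5-(hydroxymethyl)phenyl]-2-methyl-3-oxopentan-2-yl}-3-propyl-1,2-oxazole-4-carboxylate
Conditions: NaBH4 (0.5 equiv), THF/MeOH, −40 to −20 °C
Reagents that add atoms: none
Why: Chemoselective borohydride reduction, in which the aldehyde should react much faster than the dialkyl ketone next to a quaternary carbon and the twisted di-ortho-substituted aryl ketone at low temperature.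

Step 7
Reactants: 13 methyl 5-{5-[2,4,6-tris(benzyloxy)-3-butanoyl-5-(hydroxymethyl)phenyl]-2-methyl-3-oxopentan-2-yl}-3-propyl-1,2-oxazole-4-carboxylate (2.2 equiv); 3 1-[2,4,6-tris(benzyloxy)phenyl]butan-1-one
Product: 14 bis-chain precursor, 1-[2,4,6-tris(benzyloxy)-3,5-bis({2,4,6-tris(benzyloxy)-3-butanoyl-5-[4-(4-methoxycarbonyl-3-propyl-1,2-oxazol-5-yl)-4-methyl-3-oxopentyl]phenyl}methyl)phenyl]butan-1-one
Conditions: Bi(OTf)3 (5 mol %), CH2Cl2/(CF3)2CHOH, 0 °C to rt
Reagents that add atoms: none
Why: Two-fold Friedel–Crafts benzylation, in which the 2,4,6-trialkoxybenzylic alcohol ionises under mild Lewis acid and the cation should be captured at the two free positions of 3, while 13 has no free aromatic position and cannot self-condense.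

Step 8
Reactants: 14 bis-chain precursor
Product: 15 bis(isoxazole-fused enol-dione), 1-[2,4,6-tris(benzyloxy)-3,5-bis({2,4,6-tris(benzyloxy)-3-butanoyl-5-[(6-hydroxy-7,7-dimethyl-4-oxo-3-propyl-4,7-dihydro-1,2-benzoxazol-5-yl)methyl]phenyl}methyl)phenyl]butan-1-one
Conditions: KOtBu (6 equiv), THF, 0 °C to rt; 1 M aq HCl, 0 °C
Reagents that add atoms: none
Why: KOtBu reversibly deprotonates C2, the only enolisable carbon flanking each side-chain ketone, and the enolate carbon adds to the neighbouring isoxazole-4-carboxylate carbonyl (C1); loss of methoxide gives the cyclic β-diketone, whose immediate deprotonation (vinylogous acid) makes each closure irreversible. The closest known reaction type is the Dieckmann-type intramolecular Claisen condensation of δ-keto esters to cyclohexane-1,3-diones, including closures of ketone enolates onto aromatic ortho-esters that give fused hydroxy-enones. Rings A and E each close in the 6-(enolexo)-exo-trig mode, the six-membered ring being completed by the isoxazole C4–C5 bond and favoured by the gem-dimethyl group. No stereocentre is formed, because C2 ends as an enol carbon. The step needs C- over O-acylation and reaction of this enolate only: any enol lactone from O-attack is reopened by alkoxide and funnels to the stable diketone enolate, the quaternary C4 and the isoxazole lock exclude every other enolate next to an ester (and the retro-Claisen loss of the butanoyl group that a free triacylmethane would suffer), and the aryl butanoyl ketone enolates have no ester within reach of a five- or six-membered ring. The benzyl ethers remove the phenoxide that would otherwise let the new ArCH2–ring A link fragment under base.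

Step 9
Reactants: 15 bis(isoxazole-fused enol-dione)
Product: 16 bis(enaminone), in which each end ring is a 2-(1-aminobutylidene)-5-hydroxy-6,6-dimethylcyclohex-4-ene-1,3-dione carrying the ArCH2 bridge at C4
Conditions: H2 (1 atm), Raney Ni, THF/EtOH, rt
Reagents that add atoms: none
Why: Hydrogenolysis of the weak N–O bond of each 3,5-disubstituted isoxazole over nickel should unmask the β-enaminone (vinylogous amide), while aryl benzyl ethers are not cleaved over Raney Ni under these mild conditions.

Step 10
Reactants: 16 bis(enaminone)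
Product: 17 nona-O-benzyl ether of the target (all nine phenolic oxygens of rings B, C and D benzylated)
Conditions: 2 M aq HCl, THF, 60 °C
Reagents that add atoms: water, O
Why: Acid hydrolysis of the primary vinylogous amide (O-protonation, addition of water to the aminoalkylidene carbon, loss of ammonia as ammonium) should give the 2-butanoyl triones, while benzyl ethers and the diarylmethane links of the fully etherified rings are stable to dilute aqueous acid.

Step 11
Reactants: 17 nona-O-benzyl ether of the target
Product: 18 target CNP0188003.0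
Conditions: H2 (1 atm), 10% Pd/C, EtOAc/MeOH, rt
Reagents that add atoms: none
Why: Hydrogenolysis of nine aryl benzyl ethers over Pd/C under neutral conditions, to which the β-triketone and aryl ketone groups are inert, should release the nonaphenol without exposing the base-labile methylene-bridged product to alkali.

**Compound list**

1 | 1,3,5-tris(benzyloxy)benzene | c1c(OCc2ccccc2)cc(OCc2ccccc2)cc1OCc1ccccc1 | starting material
2 | butanoic acid | CCCC(=O)O | starting material
3 | 1-[2,4,6-tris(benzyloxy)phenyl]butan-1-one | CCCC(=O)c1c(OCc2ccccc2)cc(OCc2ccccc2)cc1OCc1ccccc1 | intermediate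
4 | butanal oxime | CCCC=NO | starting material
5 | methyl 4-methyl-3-oxopentanoate | COC(=O)CC(=O)C(C)C | starting material
6 | N-hydroxybutanimidoyl chloride | CCCC(Cl)=NO | intermediate (not isolated)
7 | methyl 5-(propan-2-yl)-3-propyl-1,2-oxazole-4-carboxylate | CCCc1noc(C(C)C)c1C(=O)OC | intermediate
8 | 3-chloropropanoyl chloride | ClCCC(Cl)=O | starting material
9 | methyl 5-(5-chloro-2-methyl-3-oxopentan-2-yl)-3-propyl-1,2-oxazole-4-carboxylate (β-chloro ketone) | CCCc1noc(C(C)(C)C(=O)CCCl)c1C(=O)OC | intermediate (not isolated)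
10 | methyl 5-(2-methyl-3-oxopent-4-en-2-yl)-3-propyl-1,2-oxazole-4-carboxylate | CCCc1noc(C(C)(C)C(=O)C=C)c1C(=O)OC | intermediate
11 | methyl 5-{5-[2,4,6-tris(benzyloxy)-3-butanoylphenyl]-2-methyl-3-oxopentan-2-yl}-3-propyl-1,2-oxazole-4-carboxylate | CCCC(=O)c1c(OCc2ccccc2)c(CCC(=O)C(C)(C)c2onc(CCC)c2C(=O)OC)c(OCc2ccccc2)cc1OCc1ccccc1 | intermediate
12 | methyl 5-{5-[2,4,6-tris(benzyloxy)-3-butanoyl-5-formylphenyl]-2-methyl-3-oxopentan-2-yl}-3-propyl-1,2-oxazole-4-carboxylate | CCCC(=O)c1c(OCc2ccccc2)c(CCC(=O)C(C)(C)c2onc(CCC)c2C(=O)OC)c(OCc2ccccc2)c(C=O)c1OCc1ccccc1 | intermediate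
13 | methyl 5-{5-[2,4,6-tris(benzyloxy)-3-butanoyl-5-(hydroxymethyl)phenyl]-2-methyl-3-oxopentan-2-yl}-3-propyl-1,2-oxazole-4-carboxylate | CCCC(=O)c1c(OCc2ccccc2)c(CCC(=O)C(C)(C)c2onc(CCC)c2C(=O)OC)c(OCc2ccccc2)c(CO)c1OCc1ccccc1 | intermediate
14 | bis-chain precursor: 1-[2,4,6-tris(benzyloxy)-3,5-bis({2,4,6-tris(benzyloxy)-3-butanoyl-5-[4-(4-methoxycarbonyl-3-propyl-1,2-oxazol-5-yl)-4-methyl-3-oxopentyl]phenyl}methyl)phenyl]butan-1-one | CCCC(=O)c1c(OCc2ccccc2)c(Cc2c(OCc3ccccc3)c(C(=O)CCC)c(OCc3ccccc3)c(CCC(=O)C(C)(C)c3onc(CCC)c3C(=O)OC)c2OCc2ccccc2)c(OCc2ccccc2)c(Cc2c(OCc3ccccc3)c(C(=O)CCC)c(OCc3ccccc3)c(CCC(=O)C(C)(C)c3onc(CCC)c3C(=O)OC)c2OCc2ccccc2)c1OCc1ccccc1 | intermediate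
15 | bis(isoxazole-fused enol-dione): 1-[2,4,6-tris(benzyloxy)-3,5-bis({2,4,6-tris(benzyloxy)-3-butanoyl-5-[(6-hydroxy-7,7-dimethyl-4-oxo-3-propyl-4,7-dihydro-1,2-benzoxazol-5-yl)methyl]phenyl}methyl)phenyl]butan-1-one | CCCC(=O)c1c(OCc2ccccc2)c(Cc2c(OCc3ccccc3)c(C(=O)CCC)c(OCc3ccccc3)c(CC3=C(O)C(C)(C)c4onc(CCC)c4C3=O)c2OCc2ccccc2)c(OCc2ccccc2)c(Cc2c(OCc3ccccc3)c(C(=O)CCC)c(OCc3ccccc3)c(CC3=C(O)C(C)(C)c4onc(CCC)c4C3=O)c2OCc2ccccc2)c1OCc1ccccc1 | intermediate
16 | bis(enaminone): as 15, but each isoxazole opened to a 2-(1-aminobutylidene)-5-hydroxy-6,6-dimethylcyclohex-4-ene-1,3-dione ring | CCCC(=O)c1c(OCc2ccccc2)c(Cc2c(OCc3ccccc3)c(C(=O)CCC)c(OCc3ccccc3)c(CC3=C(O)C(C)(C)C(=O)C(=C(N)CCC)C3=O)c2OCc2ccccc2)c(OCc2ccccc2)c(Cc2c(OCc3ccccc3)c(C(=O)CCC)c(OCc3ccccc3)c(CC3=C(O)C(C)(C)C(=O)C(=C(N)CCC)C3=O)c2OCc2ccccc2)c1OCc1ccccc1 | intermediate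
17 | nona-O-benzyl ether of the target | CCCC(=O)c1c(OCc2ccccc2)c(Cc2c(OCc3ccccc3)c(C(=O)CCC)c(OCc3ccccc3)c(CC3=C(O)C(C)(C)C(O)=C(C(=O)CCC)C3=O)c2OCc2ccccc2)c(OCc2ccccc2)c(Cc2c(OCc3ccccc3)c(C(=O)CCC)c(OCc3ccccc3)c(CC3=C(O)C(C)(C)C(O)=C(C(=O)CCC)C3=O)c2OCc2ccccc2)c1OCc1ccccc1 | intermediate
18 | CNP0188003.0 | CCCC(=O)C1=C(O)C(C)(C)C(O)=C(Cc2c(O)c(Cc3c(O)c(Cc4c(O)c(CC5=C(O)C(C)(C)C(O)=C(C(=O)CCC)C5=O)c(O)c(C(=O)CCC)c4O)c(O)c(C(=O)CCC)c3O)c(O)c(C(=O)CCC)c2O)C1=O | target

**Step count and risks**

Total steps: 11. Longest linear sequence: 10 steps (steps 2 to 11; step 1 is a branch that supplies 3 to steps 4 and 7).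

Steps most likely to fail:

Step 3. The tertiary carbanion may act as a base towards the acid chloride or the β-chloro ketone, and may add in conjugate fashion to the enone that forms by early elimination, so that the acylation stalls or oligomerises. The fallback sets out from 7 and comes back at 10. The same carbanion is acylated with N-methoxy-N-methylacetamide (CC(=O)N(C)OC), whose tetrahedral adduct persists until the acidic quench and so offers neither an enolisable nor a conjugated product to the carbanion. This should give the methyl ketone methyl 5-(2-methyl-3-oxobutan-2-yl)-3-propyl-1,2-oxazole-4-carboxylate F1. The missing carbon is then introduced by acid-mediated α-methylenation (paraformaldehyde, N-methylanilinium trifluoroacetate, THF, reflux), conditions under which no enolate and therefore no premature ring closure can arise, to return to 10.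

Step 7. Capture of the stabilised benzylic cation by the acyl-deactivated arene 3 may be slow, so that acid-promoted scrambling of the diarylmethane bonds and O-to-C benzyl migration compete. The fallback sets out from 13 and comes back at 14. Two equivalents of 13 are condensed under catalytic TsOH in CH2Cl2/(CF3)2CHOH with commercial 1-(2,4,6-trihydroxyphenyl)butan-1-one (CCCC(=O)c1c(O)cc(O)cc1O), whose free phenolic ring is a far stronger carbon nucleophile than 3. This should give the trimer with an unprotected ring C, 1-[2,4,6-trihydroxy-3,5-bis({2,4,6-tris(benzyloxy)-3-butanoyl-5-[4-(4-methoxycarbonyl-3-propyl-1,2-oxazol-5-yl)-4-methyl-3-oxopentyl]phenyl}methyl)phenyl]butan-1-one F2. O-Benzylation of its three phenols (BnBr, K2CO3, DMF) returns to 14.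

Step 8. Competing enolisation of the three aryl butanoyl ketones under alkoxide may lead to intermolecular Claisen or aldol oligomerisation, or the second closure may stall on the poorly soluble mono-enolate. The fallback sets out from 14 and comes back at 15. The two methyl esters are saponified (LiOH, THF/MeOH/H2O) to the diacid, the bis(isoxazole-4-carboxylic acid) analogue of 14 F3. This is converted with pentafluorophenol and a carbodiimide into the bis(pentafluorophenyl ester) of that diacid F4. Both rings are then closed by soft enolisation (MgBr2·OEt2, iPr2NEt, CH2Cl2, rt), a Lewis-acid-mediated Claisen acylation of the ketone by the activated ester that needs no alkoxide, to give 15.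

Further compounds
F1 | step 3 | methyl 5-(2-methyl-3-oxobutan-2-yl)-3-propyl-1,2-oxazole-4-carboxylate | CCCc1noc(C(C)(C)C(C)=O)c1C(=O)OC
F2 | step 7 | 1-[2,4,6-trihydroxy-3,5-bis({2,4,6-tris(benzyloxy)-3-butanoyl-5-[4-(4-methoxycarbonyl-3-propyl-1,2-oxazol-5-yl)-4-methyl-3-oxopentyl]phenyl}methyl)phenyl]butan-1-one | CCCC(=O)c1c(O)c(Cc2c(OCc3ccccc3)c(C(=O)CCC)c(OCc3ccccc3)c(CCC(=O)C(C)(C)c3onc(CCC)c3C(=O)OC)c2OCc2ccccc2)c(O)c(Cc2c(OCc3ccccc3)c(C(=O)CCC)c(OCc3ccccc3)c(CCC(=O)C(C)(C)c3onc(CCC)c3C(=O)OC)c2OCc2ccccc2)c1O
F3 | step 8 | diacid: 14 with both methyl esters replaced by carboxylic acids | CCCC(=O)c1c(OCc2ccccc2)c(Cc2c(OCc3ccccc3)c(C(=O)CCC)c(OCc3ccccc3)c(CCC(=O)C(C)(C)c3onc(CCC)c3C(=O)O)c2OCc2ccccc2)c(OCc2ccccc2)c(Cc2c(OCc3ccccc3)c(C(=O)CCC)c(OCc3ccccc3)c(CCC(=O)C(C)(C)c3onc(CCC)c3C(=O)O)c2OCc2ccccc2)c1OCc1ccccc1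
F4 | step 8 | bis(pentafluorophenyl ester) of diacid F3 | CCCC(=O)c1c(OCc2ccccc2)c(Cc2c(OCc3ccccc3)c(C(=O)CCC)c(OCc3ccccc3)c(CCC(=O)C(C)(C)c3onc(CCC)c3C(=O)Oc3c(F)c(F)c(F)c(F)c3F)c2OCc2ccccc2)c(OCc2ccccc2)c(Cc2c(OCc3ccccc3)c(C(=O)CCC)c(OCc3ccccc3)c(CCC(=O)C(C)(C)c3onc(CCC)c3C(=O)Oc3c(F)c(F)c(F)c(F)c3F)c2OCc2ccccc2)c1OCc1ccccc1
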